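**Retrosynthetic overview**

- Target ⇒ (3R,5R,6S)-5,6-epoxide: the last step makes the C8–O bond and the 2,5-dihydrofuran ring by a suprafacial 1,3-oxygen shift (vinyl-oxirane ring expansion), which sets C8.
- Epoxide ⇒ (3S)-3-hydroxy-8'-apo-β-caroten-8'-al: hydroxyl-directed syn epoxidation makes the C5–O and C6–O bonds and sets C5 and C6.
- C30 polyene ⇒ C6–C7 Suzuki coupling of a C9 cyclohexenyl triflate with a C21 octaenal boronate, the boronate coming from crocetin dialdehyde by a one-carbon boron-Wittig.
- Triflate ⇒ (4R,6R)-actinol: Mitsunobu inversion (C–O bond, sets C3), then enol triflation.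
- Ring order: the cyclohexene ring is bought, the oxirane is formed second to last, and the dihydrofuran arises last by expansion of the oxirane.

Assumption: (4R,6R)-actinol and crocetin dialdehyde are bought as catalogue carotenoid intermediates; all polyene steps are run under argon in dim light.

**Route**

Step 1
Reactants: 1 (4R,6R)-4-hydroxy-2,2,6-trimethylcyclohexanone [(4R,6R)-actinol, OH and 6-methyl trans]
Product: 2 (1S,5R)-3,3,5-trimethyl-4-oxocyclohexyl 4-nitrobenzoate [ester oxygen and 5-methyl cis; the C4-inverted ester of actinol]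
Conditions: 4-O2NC6H4CO2H, PPh3, DIAD, THF, 0 °C to rt
Reagents that add atoms: 4-nitrobenzoic acid, OC(=O)c1ccc(cc1)[N+](=O)[O-]
Why: Mitsunobu esterification, in which the oxyphosphonium of the secondary alcohol is displaced by 4-nitrobenzoate in an SN2 step with inversion, turns the bought (4R) carbinol into the (S) centre that becomes C3 of the target (oxygen on the face of the later C5 oxygen) and protects it at the same time, while the methyl-bearing centre is not touched and is erased in step 2.

Step 2
Reactants: 2 (1S,5R)-3,3,5-trimethyl-4-oxocyclohexyl 4-nitrobenzoate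
Product: 3 (1S)-3,5,5-trimethyl-4-{[(trifluoromethyl)sulfonyl]oxy}cyclohex-3-en-1-yl 4-nitrobenzoate
Conditions: Tf2O, 2,6-di-tert-butyl-4-methylpyridine, CH2Cl2, 0 °C to rt
Reagents that add atoms: trifluoromethanesulfonic anhydride, O=S(=O)(OS(=O)(=O)C(F)(F)F)C(F)(F)F
Why: Enol triflate formation under weakly basic conditions gives a single tetrasubstituted enol triflate because the ketone can enolise only towards the methyl-bearing carbon (the other alpha carbon is quaternary), and the ester and its stereocentre are inert to these conditions.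

Step 3
Reactants: 4 crocetin dialdehyde [(2E,4E,6E,8E,10E,12E,14E)-2,6,11,15-tetramethylhexadeca-2,4,6,8,10,12,14-heptaenedial; 3 equiv, excess recovered], 5 bis(pinacolatoboryl)methane [2,2'-methylenebis(4,4,5,5-tetramethyl-1,3,2-dioxaborolane)]
Product: 7 (2E,4E,6E,8E,10E,12E,14E,16E)-2,6,11,15-tetramethyl-17-(4,4,5,5-tetramethyl-1,3,2-dioxaborolan-2-yl)heptadeca-2,4,6,8,10,12,14,16-octaenal, via lithiated diborylmethane 6 (not isolated)
Conditions: 5, lithium 2,2,6,6-tetramethylpiperidide (from n-BuLi and 2,2,6,6-tetramethylpiperidine), THF, 0 °C; then 4 (3 equiv), −78 °C to rt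
Reagents that add atoms: none
Why: Boron-Wittig olefination, in which the lithiated geminal diboronate adds 1,2 to one aldehyde and syn-eliminates lithium pinacolborate to give the E-alkenyl boronate, is kept to mono-reaction by the excess of the symmetrical dial.

Step 4
Reactants: 3 (1S)-3,5,5-trimethyl-4-{[(trifluoromethyl)sulfonyl]oxy}cyclohex-3-en-1-yl 4-nitrobenzoate, 7 the C21 octaenal pinacol boronate
Product: 9 (3S)-3-hydroxy-8'-apo-β-caroten-8'-al [all-E; (2E,4E,6E,8E,10E,12E,14E,16E)-17-[(4S)-4-hydroxy-2,6,6-trimethylcyclohex-1-en-1-yl]-2,6,11,15-tetramethylheptadeca-2,4,6,8,10,12,14,16-octaenal], via coupled 4-nitrobenzoate ester 8 (not isolated)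
Conditions: Pd(OAc)2 (5 mol%), SPhos (10 mol%), K3PO4, THF/H2O 10:1, 40 °C; then MeOH, K2CO3 (cat.), rt, same flask
Reagents that add atoms: none
Why: Suzuki–Miyaura coupling (oxidative addition of the hindered enol triflate to zerovalent palladium carrying the bulky SPhos ligand, transmetalation of the alkenyl boronate with retention of E geometry, reductive elimination) forms the C6–C7 bond, after which carbonate-catalysed transesterification with methanol frees the C3 hydroxyl without touching the polyenal.

Step 5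
Reactants: 9 (3S)-3-hydroxy-8'-apo-β-caroten-8'-al
Product: 10 (3R,5R,6S)-5,6-epoxy-3-hydroxy-5,6-dihydro-8'-apo-β-caroten-8'-al [epoxide oxygen on the same ring face as the C3 hydroxyl; all-E chain]
Conditions: VO(acac)2 (5 mol%), t-BuOOH (1.3 equiv, decane), 2,6-lutidine (0.2 equiv), toluene, 0 °C; quick filtration through basic alumina
Reagents that add atoms: tert-butyl hydroperoxide, CC(C)(C)OO
Why: Hydroxyl-directed epoxidation, in which the C3 alkoxide binds the pentavalent vanadium tert-butylperoxo species formed in situ and delivers oxygen to the homoallylic tetrasubstituted C5=C6 bond from its own face, sets C5 (R) and C6 (S) syn to the hydroxyl and spares the unbound polyene and the enal, with the lutidine buffer protecting the acid-labile vinyl epoxide.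

Step 6
Reactants: 10 (3R,5R,6S)-5,6-epoxy-3-hydroxy-5,6-dihydro-8'-apo-β-caroten-8'-al
Product: 11 (3R,5R,8R)-5,8-epoxy-3-hydroxy-5,8-dihydro-8'-apo-β-caroten-8'-al [(2E,4E,6E,8E,10E,12E,14E)-15-[(2R,6R,7aR)-6-hydroxy-4,4,7a-trimethyl-2,4,5,6,7,7a-hexahydro-1-benzofuran-2-yl]-2,6,11-trimethylhexadeca-2,4,6,8,10,12,14-heptaenal; chain at C8 trans to the C5 methyl, C3 hydroxyl cis to the ring oxygen]
Conditions: Cu(hfacac)2 (5 mol%), 2,6-di-tert-butyl-4-methylpyridine (10 mol%), 4 Å MS, toluene, −20 to 0 °C
Reagents that add atoms: none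
Why: Proposed new method: a stereospecific suprafacial 1,3-oxygen shift on a fully substituted carotenoid 5,6-epoxide catalysed by the divalent copper complex Cu(hfacac)2 [copper bis(hexafluoroacetylacetonate)], in which copper held on the oxygen-bearing face by the epoxide oxygen and the syn C3 hydroxyl ionises the C6–O bond to a contact ion pair (C5 copper alkoxide and polyenyl cation) and the same oxygen bonds to C8 on the face it left before the C7–C8 bond can rotate, so that the (7E) geometry and the (6S) epoxide carbon are translated into (8R) with the chain trans to the C5 methyl, while the proton-free medium keeps the product from epimerising at C8; the closest known reaction types are the copper-catalysed ring expansion of simple vinyl oxiranes to 2,5-dihydrofurans and the stereorandom protic-acid epoxide-to-furanoid rearrangement of carotenoid epoxides.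

**Compound list**

1 | (4R,6R)-4-hydroxy-2,2,6-trimethylcyclohexanone [(4R,6R)-actinol] | O=C1C(C)(C)C[C@H](O)C[C@H]1C | starting material
2 | (1S,5R)-3,3,5-trimethyl-4-oxocyclohexyl 4-nitrobenzoate | O=C1C(C)(C)C[C@@H](OC(=O)c2ccc(cc2)[N+](=O)[O-])C[C@H]1C | intermediate
3 | (1S)-3,5,5-trimethyl-4-{[(trifluoromethyl)sulfonyl]oxy}cyclohex-3-en-1-yl 4-nitrobenzoate | CC1=C(OS(=O)(=O)C(F)(F)F)C(C)(C)C[C@@H](OC(=O)c2ccc(cc2)[N+](=O)[O-])C1 | intermediate
4 | crocetin dialdehyde [(all-E)-2,6,11,15-tetramethylhexadeca-2,4,6,8,10,12,14-heptaenedial] | O=C/C(C)=C/C=C/C(C)=C/C=C/C=C(C)/C=C/C=C(C)/C=O | starting material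
5 | bis(pinacolatoboryl)methane | CC1(C)OB(CB2OC(C)(C)C(C)(C)O2)OC1(C)C | starting material
6 | lithio-bis(pinacolatoboryl)methane | [Li]C(B1OC(C)(C)C(C)(C)O1)B1OC(C)(C)C(C)(C)O1 | intermediate
7 | (2E,4E,6E,8E,10E,12E,14E,16E)-2,6,11,15-tetramethyl-17-(4,4,5,5-tetramethyl-1,3,2-dioxaborolan-2-yl)heptadeca-2,4,6,8,10,12,14,16-octaenal | O=C/C(C)=C/C=C/C(C)=C/C=C/C=C(C)/C=C/C=C(C)/C=C/B1OC(C)(C)C(C)(C)O1 | intermediate
8 | (3S)-3-[(4-nitrobenzoyl)oxy]-8'-apo-β-caroten-8'-al (all-E; the O3 4-nitrobenzoate of compound 9) | O=C/C(C)=C/C=C/C(C)=C/C=C/C=C(C)/C=C/C=C(C)/C=C/C1=C(C)C[C@H](OC(=O)c2ccc(cc2)[N+](=O)[O-])CC1(C)C | intermediate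
9 | (3S)-3-hydroxy-8'-apo-β-caroten-8'-al (all-E) | O=C/C(C)=C/C=C/C(C)=C/C=C/C=C(C)/C=C/C=C(C)/C=C/C1=C(C)C[C@H](O)CC1(C)C | intermediate
10 | (3R,5R,6S)-5,6-epoxy-3-hydroxy-5,6-dihydro-8'-apo-β-caroten-8'-al (all-E) | O=C/C(C)=C/C=C/C(C)=C/C=C/C=C(C)/C=C/C=C(C)/C=C/[C@]12C(C)(C)C[C@@H](O)C[C@@]1(C)O2 | intermediate
11 | (3R,5R,8R)-5,8-epoxy-3-hydroxy-5,8-dihydro-8'-apo-β-caroten-8'-al (all-E) | C\C(C=O)=C/C=C/C(C)=C/C=C/C=C(C)/C=C/C=C(\C)[C@H]1C=C2C(C)(C)C[C@@H](O)C[C@@]2(C)O1 | target

**Totals**

Total step count: 6. Longest linear sequence: 5 (steps 1, 2, 4, 5, 6 from compound 1).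

**Steps most likely to fail, with fallbacks**

Step 6 (the proposed copper-catalysed stereospecific ring expansion; the risks are a sluggish reaction, or loss of C8 fidelity if the ion pair lives long enough to rotate). The fallback uses known chemistry and trades kinetic stereocontrol for equilibration and separation. It sets out from 10: the classical protic-acid furanoid rearrangement (about 0.02 M HCl in CHCl3, rt, minutes, quenched with NaHCO3) gives 11 together with its C8 epimer (3R,5R,8S)-5,8-epoxy-3-hydroxy-5,8-dihydro-8'-apo-β-caroten-8'-al F6. The two are separated by semi-preparative HPLC, and F6 is returned to the same acid, which re-opens the ring to the common cation and re-equilibrates C8, so it can be recycled. The fallback comes back to the route at 11.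

Step 5 (directed epoxidation in the presence of a heptaene and an enal; the risks are over-oxidation and premature opening of the epoxide on the Lewis-acidic vanadium). The fallback gives up substrate-directed metal catalysis and uses the intrinsic nucleophilicity of the tetrasubstituted ring alkene towards a peracid, the standard way of making carotenoid 5,6-epoxides. It sets out from 9: monoperphthalic acid in Et2O over NaHCO3 at 0 °C gives 10 together with the anti epoxide (3R,5S,6R)-5,6-epoxy-3-hydroxy-5,6-dihydro-8'-apo-β-caroten-8'-al F5. F5 is removed by HPLC on a base-deactivated phase. The fallback comes back to the route at 10.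

Step 4 (Suzuki coupling of a doubly flanked enol triflate with a light- and base-sensitive octaenal boronate). The fallback moves the C–C bond formation from C6–C7 to C7=C8 and uses a Wittig reaction, the classical C10 + C20 carotenoid assembly. It sets out from 3:
- Palladium-catalysed methoxycarbonylation (Pd(OAc)2, dppp, CO, MeOH, Et3N, DMF, 70 °C) gives methyl (4S)-2,6,6-trimethyl-4-[(4-nitrobenzoyl)oxy]cyclohex-1-ene-1-carboxylate F1.
- i-Bu2AlH (CH2Cl2, −78 °C) reduces both esters to (1S)-4-(hydroxymethyl)-3,5,5-trimethylcyclohex-3-en-1-ol F2.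
- PPh3·HBr in MeOH converts only the allylic primary alcohol into {[(4S)-4-hydroxy-2,6,6-trimethylcyclohex-1-en-1-yl]methyl}triphenylphosphonium bromide F3.
- The ylide of F3 (NaOMe, MeOH/CH2Cl2) condenses with an excess of crocetin dialdehyde 4 to give 9 together with its hindered isomer (3S,7Z)-3-hydroxy-8'-apo-β-caroten-8'-al F4, which is converted into 9 by warming in heptane with a trace of iodine.

The fallback comes back to the route at 9 and makes compounds 5 to 8, and with them step 3, unnecessary.

**Further compounds**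

F1 | step 4 | methyl (4S)-2,6,6-trimethyl-4-[(4-nitrobenzoyl)oxy]cyclohex-1-ene-1-carboxylate | COC(=O)C1=C(C)C[C@H](OC(=O)c2ccc(cc2)[N+](=O)[O-])CC1(C)C
F2 | step 4 | (1S)-4-(hydroxymethyl)-3,5,5-trimethylcyclohex-3-en-1-ol | OCC1=C(C)C[C@H](O)CC1(C)C
F3 | step 4 | {[(4S)-4-hydroxy-2,6,6-trimethylcyclohex-1-en-1-yl]methyl}triphenylphosphonium bromide | O[C@H]1CC(C)=C(C[P+](c2ccccc2)(c2ccccc2)c2ccccc2)C(C)(C)C1.[Br-]
F4 | step 4 | (3S,7Z)-3-hydroxy-8'-apo-β-caroten-8'-al | O=C/C(C)=C/C=C/C(C)=C/C=C/C=C(C)/C=C/C=C(C)/C=C\C1=C(C)C[C@H](O)CC1(C)C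
F5 | step 5 | (3R,5S,6R)-5,6-epoxy-3-hydroxy-5,6-dihydro-8'-apo-β-caroten-8'-al | O=C/C(C)=C/C=C/C(C)=C/C=C/C=C(C)/C=C/C=C(C)/C=C/[C@@]12C(C)(C)C[C@@H](O)C[C@]1(C)O2
F6 | step 6 | (3R,5R,8S)-5,8-epoxy-3-hydroxy-5,8-dihydro-8'-apo-β-caroten-8'-al | C\C(C=O)=C/C=C/C(C)=C/C=C/C=C(C)/C=C/C=C(\C)[C@@H]1C=C2C(C)(C)C[C@@H](O)C[C@@]2(C)O1
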